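The numbers in the tables come from a simulation for substances that don't exist.

These flasks differ in catalyst.

| flask | left-handed substrate | right-handed substrate | gas | catalyst | remark | time |
|---|---|---|---|---|---|---|
| north-east | 0.075 M | 0.075 M | 1.8 mM (held) | 0.10 mM | run made earlier |  |
| larch | 0.050 M | 0.050 M | 1.8 mM (held) | 0.050 mM |  | 30 h |
| ash | 0.050 M | 0.050 M | 1.8 mM (held) | 0.060 mM |  | 30 h |
| oak | 0.050 M | 0.050 M | 1.8 mM (held) | 0.030 mM |  | 30 h |
| elm | 0.050 M | 0.050 M | 1.8 mM (held) | 0.025 mM |  | 30 h |
| cedar | 0.050 M | 0.050 M | 1.8 mM (held) | 0.10 mM |  | 30 h |

north-east run (percent of the left-handed substrate and right-handed substrate together charged)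

| time / h | left-handed product / % | left-handed substrate / % |
|---|---|---|
| 4.00 | 4 | 51 |
| 8.00 | 5 | 46 |
| 10.0 | 8 | 43 |
| 15.0 | 14 | 43 |
| 20.0 | 18 | 37 |

(standard deviation of a reading: 1.5 percentage points)

- catalyst is single-handed; left-handed substrate and right-handed substrate are mirror images of each other, charged as a racemate, each of them at the stated concentration
- at the start none of coupling partner is dissolved
- candidate steps: coupling partner + catalyst + right-handed substrate -> catalyst + right-handed product; coupling partner + catalyst + left-handed substrate -> catalyst + left-handed product; left-handed substrate <-> right-handed substrate; gas <-> coupling partner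
- no earlier run changes the charge of catalyst; that part of a forecast is a guess

1. all flasks from highest to lowest amount of left-handed product, in percent of the left-handed substrate and right-handed substrate together charged, at 30 h (larch / ash / oak / elm / cedar)
2. the amount of left-handed product, in percent of the left-handed substrate and right-handed substrate together charged of the flask you put first, at 30 h
3. the amount of left-handed product, in percent of the left-handed substrate and right-handed substrate together charged of the flask you put last, at 30 h

I begin with a clock I can read. The north-east run gives me the pace, the left-handed product made per hour at 0.10 mM of catalyst with the gas held: 1.31 mM h⁻¹. At that pace the left-handed substrate of the first reading would last 58.3 h. The faster rung shows at 4.00 h: product is already there, and left-handed substrate plus product reads 55.0%, above the 50% charged, so the change of hand is already at work. Because the uptake of gas as coupling partner and the change of hand both show within a time shorter than the substrate clock, I treat them as settled: the two substrates stay equal, and coupling partner is made as fast as it is used.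

That leaves the coupling, whose rate carries catalyst and substrate multiplied together, so the falling substrate of the north-east run stands in for a falling catalyst charge. Left-handed substrate drops to 0.725 of its first reading, yet the pace reads 1.00 mM h⁻¹ early and 1.50 mM h⁻¹ late. Within the scatter it shows no fall, so I guess the pace goes with the square root of the catalyst charge.

Cedar has the run's catalyst and starts with 0.050 M of left-handed substrate, near the 0.0555 M of the last reading, so I give it the full pace: 39.4%. Elm then gets 19.7%.

The forecast gives cedar > ash > larch > oak > elm, with 27% for cedar and 8.5% for elm, in its words: “No run varied catalyst, so this is a guess”; my two figures stand higher.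

The flasks give cedar > ash > larch > oak > elm, with 33.8% for cedar and 15.3% for elm.

    coupling partner + catalyst + right-handed substrate → catalyst + right-handed product (k = 1.40 × 10⁵ L² mol⁻² h⁻¹)
    coupling partner + catalyst + left-handed substrate → catalyst + left-handed product (k = 3.30 × 10⁵ L² mol⁻² h⁻¹)
    left-handed substrate ⇌ right-handed substrate (k = 1.10 h⁻¹)
    gas ⇌ coupling partner, rate k4*(csat - [coupling partner]) (kL = 1.90 h⁻¹)

Cedar's pace, averaged over 30 h, is 1.13 mM h⁻¹ against the 1.31 mM h⁻¹ I carried, and the square root brings it to 0.894 mM h⁻¹ for a further flask like elm but with 6.3 × 10⁻⁵ M of catalyst, whose own average is 0.903 mM h⁻¹. In elm at 13.6 h coupling partner is made 1.00 times as fast as it is used, and at 15.0 h elm holds 0.00141 M of it against 9.38 × 10⁻⁴ M in cedar, so at that time catalyst times partner in cedar is 2.66 times that in elm.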